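**Retrosynthetic overview**

1. Cembrane numbering is used: C1 (ring-fusion CH carrying C15), C2 (ring-fusion CH–O), C3=C4(CH3), C5, C6=C7, C8(CH3)(OH), C9, C10, C11–C12(CH3) oxirane, C13 (OAc), C14; lactone C15(=C17H2)–C16(=O)–O–C2.
2. The enabling feature is the (E)-allylic tertiary alcohol C6=C7–C8(CH3)(OH) inside the 14-membered carbocycle. It is the retron of a reductive union of a terminal alkyne (C6≡C7H) with a methyl ketone (C8), so the C7–C8 ring bond, the E-alkene and the C8 stereocentre are made together by a nickel-catalysed reductive macrocyclization of the acyclic ynone 28.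
3. 28 comes from a C13–C14 union (Fukuyama coupling, then chelation-controlled reduction) of a cis-γ-lactone alkylzinc (C1–C7, C14–C16; fragments A and B) with an epoxy thioester (C8–C13, ketone masked as a vinyl group; fragment C).
4. Ring order: oxirane (asymmetric epoxidation) and γ-lactone (auxiliary-controlled anti-aldol, lactonization) on separate fragments, then the 14-membered carbocycle in the key step.
5. End game: α-methylenation of the lactone, desilylation, selective acetylation at C13.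

Key step: step 20

Assumption: the magnesium-catalysed anti-aldol of step 7 is taken to proceed through the chelated Z-enolate with attack opposite the benzyl group, which is why the (R)-auxiliary is specified; with the opposite facial sense the (S)-auxiliary would be used.

**Route**

Step 1
Reactants: 1 3-methylbut-2-en-1-yl acetate (prenyl acetate)
Product: 2 (E)-4-hydroxy-3-methylbut-2-en-1-yl acetate
Conditions: SeO2 (cat.), t-BuOOH, salicylic acid (cat.), CH2Cl2, rt
Reagents that add atoms: tert-butyl hydroperoxide CC(C)(C)OO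
Why: SeO2-catalysed allylic oxidation (ene reaction, then [2,3]-sigmatropic shift) hydroxylates the methyl group trans to the CH2OAc chain, which fixes the E geometry of the later C3=C4 bond.

Step 2
Reactants: 2 (E)-4-hydroxy-3-methylbut-2-en-1-yl acetate
Product: 3 (E)-4-bromo-3-methylbut-2-en-1-yl acetate
Conditions: CBr4, PPh3, CH2Cl2, 0 °C
Reagents that add atoms: carbon tetrabromide BrC(Br)(Br)Br
Why: Appel reaction, an SN2 displacement on the alkoxyphosphonium salt that should leave the alkene position and geometry untouched.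

Step 3
Reactants: 3 (E)-4-bromo-3-methylbut-2-en-1-yl acetate; 4 ethynyltrimethylsilane
Product: 5 (E)-3-methyl-6-(trimethylsilyl)hex-2-en-5-yn-1-yl acetate
Conditions: CuI (10 mol%), K2CO3, Bu4NI (cat.), DMF, rt
Reagents that add atoms: none
Why: Copper-mediated coupling of a terminal alkyne with a primary allylic bromide (copper acetylide, direct SN2 at the unhindered CH2Br) builds the skipped enyne C4–C7, the silyl group preventing double alkylation.

Step 4
Reactants: 5 (E)-3-methyl-6-(trimethylsilyl)hex-2-en-5-yn-1-yl acetate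
Product: 6 (E)-3-methyl-6-(trimethylsilyl)hex-2-en-5-yn-1-ol
Conditions: i-Bu2AlH, CH2Cl2, −78 °C
Reagents that add atoms: none
Why: Hydride cleavage of the acetate is chosen over methanolysis because basic methanol would also remove the alkynyl silyl group.

Step 5
Reactants: 6 (E)-3-methyl-6-(trimethylsilyl)hex-2-en-5-yn-1-ol
Product: 7 (E)-3-methyl-6-(trimethylsilyl)hex-2-en-5-ynal (fragment A)
Conditions: MnO2, CH2Cl2, rt
Reagents that add atoms: none
Why: MnO2 oxidizes the allylic alcohol selectively to the enal without E/Z isomerization or attack on the skipped enyne.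

Step 6
Reactants: 8 (4R)-4-benzyl-1,3-oxazolidin-2-one; 9 methyl 4-chloro-4-oxobutanoate
Product: 10 methyl 4-[(4R)-4-benzyl-2-oxo-1,3-oxazolidin-3-yl]-4-oxobutanoate (fragment B)
Conditions: n-BuLi, THF, −78 °C; then 9
Reagents that add atoms: none
Why: N-acylation of the lithiated oxazolidinone by the acid chloride installs the auxiliary on the succinate half ester.

Step 7
Reactants: 10 methyl 4-[(4R)-4-benzyl-2-oxo-1,3-oxazolidin-3-yl]-4-oxobutanoate; 7 (E)-3-methyl-6-(trimethylsilyl)hex-2-en-5-ynal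
Product: 13 (4R)-4-benzyl-3-{[(2S,3S)-2-[(E)-2-methyl-5-(trimethylsilyl)pent-1-en-4-yn-1-yl]-5-oxooxolan-3-yl]carbonyl}-1,3-oxazolidin-2-one, via O-silyl anti-aldol adduct 11 (not isolated), via anti-aldol hydroxy ester 12 (not isolated)
Conditions: MgCl2 (20 mol%), Et3N, Me3SiCl, EtOAc, rt; then 1 M HCl, THF; then PPTS (cat.), toluene, 50 °C
Reagents that add atoms: none
Why: Magnesium-catalysed Evans anti-aldol: soft enolization gives the chelated Z-enolate of the imide only (the ester is far less acidic), the enal adds anti on the face opposite the benzyl group and so sets C1 and C2 together, and after desilylation the anti adduct closes onto the methyl ester to give the cis-γ-lactone.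

Step 8
Reactants: 13 lactone imide
Product: 14 (4R,5S)-4-(hydroxymethyl)-5-[(E)-2-methyl-5-(trimethylsilyl)pent-1-en-4-yn-1-yl]oxolan-2-one
Conditions: NaBH4, THF/H2O (4:1), 0 °C
Reagents that add atoms: none
Why: Borohydride reduces the doubly activated exocyclic imide carbonyl faster than the γ-lactone and releases the auxiliary, giving the C14 hydroxymethyl group.

Step 9
Reactants: 14 hydroxymethyl lactone
Product: 15 (4S,5S)-4-(iodomethyl)-5-[(E)-2-methyl-5-(trimethylsilyl)pent-1-en-4-yn-1-yl]oxolan-2-one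
Conditions: I2, PPh3, imidazole, CH2Cl2, 0 °C to rt
Reagents that add atoms: iodine II
Why: Appel-type iodination (alkoxyphosphonium iodide, SN2) of the primary alcohol; no stereocentre is involved.

Step 10
Reactants: 16 pent-4-enal; 17 methyl 2-[bis(2,2,2-trifluoroethoxy)phosphoryl]propanoate
Product: 18 methyl (Z)-2-methylhepta-2,6-dienoate
Conditions: 17, KHMDS, 18-crown-6, THF, −78 °C; then 16
Reagents that add atoms: none
Why: Still–Gennari olefination: the electron-poor phosphonate eliminates fast from the kinetically formed adduct and should give the Z-trisubstituted enoate needed for the cis-oxirane.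

Step 11
Reactants: 18 methyl (Z)-2-methylhepta-2,6-dienoate
Product: 19 (Z)-2-methylhepta-2,6-dien-1-ol
Conditions: i-Bu2AlH, CH2Cl2, −78 to 0 °C
Reagents that add atoms: none
Why: 1,2-Reduction of the ester to the allylic alcohol with retention of the Z geometry.

Step 12
Reactants: 19 (Z)-2-methylhepta-2,6-dien-1-ol
Product: 20 [(2R,3S)-3-(but-3-en-1-yl)-2-methyloxiran-2-yl]methanol
Conditions: Ti(OiPr)4 (10 mol%), D-(−)-diethyl tartrate (12 mol%), t-BuOOH, 4 Å MS, CH2Cl2, −20 °C
Reagents that add atoms: tert-butyl hydroperoxide CC(C)(C)OO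
Why: Sharpless asymmetric epoxidation: the titanium D-(−)-tartrate complex delivers oxygen to one face of the allylic alcohol under reagent control, setting C11 and C12 as the cis-oxirane, while the isolated terminal alkene is not touched.

Step 13
Reactants: 20 epoxy alcohol
Product: 21 (2S,3S)-3-(but-3-en-1-yl)-2-methyloxirane-2-carboxylic acid
Conditions: TEMPO (cat.), PhI(OAc)2, MeCN/pH 7 buffer, rt
Reagents that add atoms: water O
Why: Oxoammonium (TEMPO) oxidation of the primary alcohol through the aldehyde hydrate to the acid under neutral conditions that spare the oxirane and the alkene.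

Step 14
Reactants: 21 epoxy acid
Product: 22 S-ethyl (2S,3S)-3-(but-3-en-1-yl)-2-methyloxirane-2-carbothioate (fragment C)
Conditions: EtSH, DCC, DMAP (cat.), CH2Cl2, 0 °C
Reagents that add atoms: ethanethiol CCS
Why: Steglich-type (carbodiimide, DMAP) thioesterification of the hindered acid.

Step 15
Reactants: 15 iodomethyl lactone; 22 epoxy thioester
Product: 24 (4S,5R)-4-{2-[(2S,3S)-3-(but-3-en-1-yl)-2-methyloxiran-2-yl]-2-oxoethyl}-5-[(E)-2-methyl-5-(trimethylsilyl)pent-1-en-4-yn-1-yl]oxolan-2-one, via alkylzinc iodide 23 (not isolated)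
Conditions: 15, Zn dust (activated with BrCH2CH2Br, Me3SiCl), THF, 35 °C; then 22, PdCl2(PPh3)2 (5 mol%), toluene, rt
Reagents that add atoms: none
Why: Fukuyama coupling: zinc inserts into the primary C–I bond (the lactone is tolerated) and palladium-catalysed acyl transfer from the thioester gives the ketone without over-addition, forming the C13–C14 bond with all stereocentres untouched.

Step 16
Reactants: 24 epoxy ketone
Product: 25 (4S,5R)-4-{(2R)-2-[(2R,3S)-3-(but-3-en-1-yl)-2-methyloxiran-2-yl]-2-hydroxyethyl}-5-[(E)-2-methyl-5-(trimethylsilyl)pent-1-en-4-yn-1-yl]oxolan-2-one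
Conditions: Zn(BH4)2, Et2O, −30 °C
Reagents that add atoms: none
Why: Chelation-controlled Zn(BH4)2 reduction of an α,β-epoxy ketone: zinc bridges the carbonyl and oxirane oxygens and hydride enters from the face opposite the oxirane C–C bond and its cis C10 chain, which should give the anti (erythro) epoxy alcohol with the C13 configuration of the target, while the lactone is not reduced at this temperature.

Step 17
Reactants: 25 epoxy alcohol
Product: 26 (4S,5R)-4-{(2R)-2-[(2S,3S)-3-(but-3-en-1-yl)-2-methyloxiran-2-yl]-2-[(tert-butyldimethylsilyl)oxy]ethyl}-5-[(E)-2-methyl-5-(trimethylsilyl)pent-1-en-4-yn-1-yl]oxolan-2-one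
Conditions: TBSOTf, 2,6-lutidine, CH2Cl2, −78 °C
Reagents that add atoms: tert-butyldimethylsilyl trifluoromethanesulfonate CC(C)(C)[Si](C)(C)OS(=O)(=O)C(F)(F)F
Why: Silylation of the hindered secondary alcohol with the silyl triflate gives a group that should survive the base, nickel/silane and LDA of steps 19 to 21.

Step 18
Reactants: 26 silyl ether
Product: 27 (4S,5R)-4-{(2R)-2-[(tert-butyldimethylsilyl)oxy]-2-[(2S,3S)-2-methyl-3-(3-oxobutyl)oxiran-2-yl]ethyl}-5-[(E)-2-methyl-5-(trimethylsilyl)pent-1-en-4-yn-1-yl]oxolan-2-one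
Conditions: PdCl2 (10 mol%), Cu(OAc)2 (20 mol%), O2 (1 atm), DMA/H2O (7:1), rt
Reagents that add atoms: water O
Why: Tsuji–Wacker oxidation: Markovnikov hydroxypalladation and β-hydride elimination at the only monosubstituted alkene unmask the C8 methyl ketone, the copper acetate co-catalyst keeping the medium non-acidic for the oxirane.

Step 19
Reactants: 27 silyl alkyne methyl ketone
Product: 28 (4S,5R)-4-{(2R)-2-[(tert-butyldimethylsilyl)oxy]-2-[(2S,3S)-2-methyl-3-(3-oxobutyl)oxiran-2-yl]ethyl}-5-[(E)-2-methylpent-1-en-4-yn-1-yl]oxolan-2-one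
Conditions: K2CO3 (0.3 equiv), MeOH, 0 °C
Reagents that add atoms: none
Why: Methoxide-induced protodesilylation of the alkynylsilane frees the terminal alkyne; the alkyl silyl ether is stable to these conditions.

Step 20
Reactants: 28 seco-ynone
Product: 29 (1S,2R,3E,6E,8S,11S,12S,13R)-13-[(tert-butyldimethylsilyl)oxy]-11,12-epoxy-8-[(triethylsilyl)oxy]-17-norcembra-3,6-dien-16,2-olide (target skeleton with CH2 at C15)
Conditions: Ni(cod)2 (30 mol%), (4R,5R)-1,3-bis(2-isopropylphenyl)-4,5-diphenylimidazolinium tetrafluoroborate (30 mol%), KOt-Bu (30 mol%), Et3SiH (5 equiv), THF, syringe-pump addition of 28 to 2 mM, rt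
Reagents that add atoms: triethylsilane CC[SiH](CC)CC
Why: Proposed new method: zerovalent nickel carrying the N-heterocyclic carbene binds the terminal alkyne and the methyl ketone of 28 and couples them oxidatively through the unsubstituted alkyne carbon to a five-membered oxanickelacyclopentene (Ni–O–C8–C7=C6), which Et3SiH cleaves by σ-bond metathesis at Ni–O (giving the O–SiEt3 group) followed by C–H reductive elimination; the closest known reactions are the nickel/carbene/silane reductive macrocyclization of ynals to 14- to 22-membered (E)-allylic silyl ethers and the nickel-catalysed reductive cyclization of alkynyl ketones to five- and six-membered tertiary allylic alcohols. The 14-membered carbocycle closes endo with respect to the alkyne (14-endo-dig, both alkyne carbons in the ring) and exo with respect to the carbonyl (oxygen outside the ring). The C6=C7 bond must be E because the new C–C bond and the hydrogen from silicon are delivered syn across the alkyne. The new C8 stereocentre is set by the ketone face that enters the metallacycle, which the C2-symmetric chiral carbene is meant to dictate by differentiating CH3 from the C9 methylene arm, the nearest resident stereocentre (C11) being three bonds away and not relied on; if the sense proves mismatched, the mirror-image ligand is used. The step needs regioselectivity for the alkyne terminus (secured by the unsubstituted terminus and a carbene no larger than IMes) and chemoselectivity for the alkyne/ketone pair (secured by the substrate having no other good π-acceptor: the lactone is still saturated, the remaining alkene and the oxirane are trisubstituted, and the C13 hydroxyl is silylated). The in situ O-silylation also keeps the new tertiary alkoxide from opening the 1,4-related oxirane.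

Step 21
Reactants: 29 macrocyclic bis(silyl ether)
Product: 32 (1S,2S,3E,6E,8S,11S,12S,13R)-13-[(tert-butyldimethylsilyl)oxy]-11,12-epoxy-8-[(triethylsilyl)oxy]cembra-3,6,15(17)-trien-16,2-olide, via Mannich base 30 (not isolated), via trimethylammonium iodide 31 (not isolated)
Conditions: LDA, THF, −78 °C; CH2=NMe2+ I−, −78 °C to rt; then MeI, MeOH; then aq. NaHCO3, CH2Cl2
Reagents that add atoms: N,N-dimethylmethyleneiminium iodide (Eschenmoser's salt) C=[N+](C)C.[I-]
Why: Eschenmoser methylenation: the lactone enolate (the only carbonyl α-position in 29) undergoes a Mannich reaction with the iminium salt, and N-methylation followed by base-induced elimination of trimethylamine gives the exocyclic C15=C17 alkene.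

Step 22
Reactants: 32 α-methylene lactone bis(silyl ether)
Product: 33 (1S,2S,3E,6E,8S,11S,12R,13R)-11,12-epoxy-8,13-dihydroxycembra-3,6,15(17)-trien-16,2-olide (spatial arrangement as in the target)
Conditions: HF·pyridine, pyridine, THF, 0 °C to rt
Reagents that add atoms: none
Why: Fluoride cleavage of both silyl ethers; the excess pyridine keeps the medium from protonating the oxirane that lies 1,4 to the freed tertiary alcohol.

Step 23
Reactants: 33 diol
Product: 34 CNP0288879.2, (1S,2S,3E,6E,8S,11S,12S,13R)-13-acetoxy-11,12-epoxy-8-hydroxycembra-3,6,15(17)-trien-16,2-olide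
Conditions: Ac2O, pyridine, DMAP (cat.), CH2Cl2, 0 °C
Reagents that add atoms: acetic anhydride CC(=O)OC(C)=O
Why: DMAP-catalysed acylation differentiates the secondary C13 hydroxyl from the tertiary C8 hydroxyl, which is inert under these conditions.

**Compound list**

1 | 3-methylbut-2-en-1-yl acetate | CC(C)=CCOC(C)=O | starting material
2 | (E)-4-hydroxy-3-methylbut-2-en-1-yl acetate | CC(=O)OC/C=C(\C)CO | intermediate
3 | (E)-4-bromo-3-methylbut-2-en-1-yl acetate | CC(=O)OC/C=C(\C)CBr | intermediate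
4 | ethynyltrimethylsilane | C#C[Si](C)(C)C | starting material
5 | (E)-3-methyl-6-(trimethylsilyl)hex-2-en-5-yn-1-yl acetate | CC(=O)OC/C=C(\C)CC#C[Si](C)(C)C | intermediate
6 | (E)-3-methyl-6-(trimethylsilyl)hex-2-en-5-yn-1-ol | OC/C=C(\C)CC#C[Si](C)(C)C | intermediate
7 | (E)-3-methyl-6-(trimethylsilyl)hex-2-en-5-ynal | O=C/C=C(\C)CC#C[Si](C)(C)C | intermediate
8 | (4R)-4-benzyl-1,3-oxazolidin-2-one | O=C1N[C@H](Cc2ccccc2)CO1 | starting material
9 | methyl 4-chloro-4-oxobutanoate | COC(=O)CCC(Cl)=O | starting material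
10 | methyl 4-[(4R)-4-benzyl-2-oxo-1,3-oxazolidin-3-yl]-4-oxobutanoate | COC(=O)CCC(=O)N1C(=O)OC[C@H]1Cc1ccccc1 | intermediate
11 | methyl (3S,4S,5E)-3-{[(4R)-4-benzyl-2-oxo-1,3-oxazolidin-3-yl]carbonyl}-6-methyl-9-(trimethylsilyl)-4-[(trimethylsilyl)oxy]non-5-en-8-ynoate | C[Si](C)(C)C#CC/C(C)=C/[C@H](O[Si](C)(C)C)[C@H](CC(=O)OC)C(=O)N1C(=O)OC[C@H]1Cc1ccccc1 | intermediate
12 | methyl (3S,4S,5E)-3-{[(4R)-4-benzyl-2-oxo-1,3-oxazolidin-3-yl]carbonyl}-4-hydroxy-6-methyl-9-(trimethylsilyl)non-5-en-8-ynoate | C[Si](C)(C)C#CC/C(C)=C/[C@H](O)[C@H](CC(=O)OC)C(=O)N1C(=O)OC[C@H]1Cc1ccccc1 | intermediate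
13 | (4R)-4-benzyl-3-{[(2S,3S)-2-[(E)-2-methyl-5-(trimethylsilyl)pent-1-en-4-yn-1-yl]-5-oxooxolan-3-yl]carbonyl}-1,3-oxazolidin-2-one | C[Si](C)(C)C#CC/C(C)=C/[C@@H]1OC(=O)C[C@@H]1C(=O)N1C(=O)OC[C@H]1Cc1ccccc1 | intermediate
14 | (4R,5S)-4-(hydroxymethyl)-5-[(E)-2-methyl-5-(trimethylsilyl)pent-1-en-4-yn-1-yl]oxolan-2-one | C[Si](C)(C)C#CC/C(C)=C/[C@@H]1OC(=O)C[C@@H]1CO | intermediate
15 | (4S,5S)-4-(iodomethyl)-5-[(E)-2-methyl-5-(trimethylsilyl)pent-1-en-4-yn-1-yl]oxolan-2-one | C[Si](C)(C)C#CC/C(C)=C/[C@@H]1OC(=O)C[C@@H]1CI | intermediate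
16 | pent-4-enal | C=CCCC=O | starting material
17 | methyl 2-[bis(2,2,2-trifluoroethoxy)phosphoryl]propanoate | COC(=O)C(C)P(=O)(OCC(F)(F)F)OCC(F)(F)F | starting material
18 | methyl (Z)-2-methylhepta-2,6-dienoate | COC(=O)/C(C)=C\CCC=C | intermediate
19 | (Z)-2-methylhepta-2,6-dien-1-ol | OC/C(C)=C\CCC=C | intermediate
20 | [(2R,3S)-3-(but-3-en-1-yl)-2-methyloxiran-2-yl]methanol | OC[C@@]1(C)O[C@H]1CCC=C | intermediate
21 | (2S,3S)-3-(but-3-en-1-yl)-2-methyloxirane-2-carboxylic acid | OC(=O)[C@@]1(C)O[C@H]1CCC=C | intermediate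
22 | S-ethyl (2S,3S)-3-(but-3-en-1-yl)-2-methyloxirane-2-carbothioate | CCSC(=O)[C@@]1(C)O[C@H]1CCC=C | intermediate
23 | {[(2S,3S)-2-[(E)-2-methyl-5-(trimethylsilyl)pent-1-en-4-yn-1-yl]-5-oxooxolan-3-yl]methyl}zinc iodide | C[Si](C)(C)C#CC/C(C)=C/[C@@H]1OC(=O)C[C@@H]1C[Zn]I | intermediate
24 | (4S,5R)-4-{2-[(2S,3S)-3-(but-3-en-1-yl)-2-methyloxiran-2-yl]-2-oxoethyl}-5-[(E)-2-methyl-5-(trimethylsilyl)pent-1-en-4-yn-1-yl]oxolan-2-one | C[Si](C)(C)C#CC/C(C)=C/[C@@H]1OC(=O)C[C@@H]1CC(=O)[C@@]2(C)O[C@H]2CCC=C | intermediate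
25 | (4S,5R)-4-{(2R)-2-[(2R,3S)-3-(but-3-en-1-yl)-2-methyloxiran-2-yl]-2-hydroxyethyl}-5-[(E)-2-methyl-5-(trimethylsilyl)pent-1-en-4-yn-1-yl]oxolan-2-one | C[Si](C)(C)C#CC/C(C)=C/[C@@H]1OC(=O)C[C@@H]1C[C@@H](O)[C@@]2(C)O[C@H]2CCC=C | intermediate
26 | (4S,5R)-4-{(2R)-2-[(2S,3S)-3-(but-3-en-1-yl)-2-methyloxiran-2-yl]-2-[(tert-butyldimethylsilyl)oxy]ethyl}-5-[(E)-2-methyl-5-(trimethylsilyl)pent-1-en-4-yn-1-yl]oxolan-2-one | C[Si](C)(C)C#CC/C(C)=C/[C@@H]1OC(=O)C[C@@H]1C[C@@H](O[Si](C)(C)C(C)(C)C)[C@@]2(C)O[C@H]2CCC=C | intermediate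
27 | (4S,5R)-4-{(2R)-2-[(tert-butyldimethylsilyl)oxy]-2-[(2S,3S)-2-methyl-3-(3-oxobutyl)oxiran-2-yl]ethyl}-5-[(E)-2-methyl-5-(trimethylsilyl)pent-1-en-4-yn-1-yl]oxolan-2-one | C[Si](C)(C)C#CC/C(C)=C/[C@@H]1OC(=O)C[C@@H]1C[C@@H](O[Si](C)(C)C(C)(C)C)[C@@]2(C)O[C@H]2CCC(C)=O | intermediate
28 | (4S,5R)-4-{(2R)-2-[(tert-butyldimethylsilyl)oxy]-2-[(2S,3S)-2-methyl-3-(3-oxobutyl)oxiran-2-yl]ethyl}-5-[(E)-2-methylpent-1-en-4-yn-1-yl]oxolan-2-one | C#CC/C(C)=C/[C@@H]1OC(=O)C[C@@H]1C[C@@H](O[Si](C)(C)C(C)(C)C)[C@@]2(C)O[C@H]2CCC(C)=O | intermediate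
29 | (1S,2R,3E,6E,8S,11S,12S,13R)-13-[(tert-butyldimethylsilyl)oxy]-11,12-epoxy-8-[(triethylsilyl)oxy]-17-norcembra-3,6-dien-16,2-olide | C1C(=O)O[C@H]2/C=C(\C)C/C=C/[C@@](C)(O[Si](CC)(CC)CC)CC[C@@H]3O[C@]3(C)[C@H](O[Si](C)(C)C(C)(C)C)C[C@@H]12 | intermediate
30 | Mannich base: 29 carrying CH2NMe2 at C15 (C15 epimers) | CN(C)CC1C(=O)O[C@H]2/C=C(\C)C/C=C/[C@@](C)(O[Si](CC)(CC)CC)CC[C@@H]3O[C@]3(C)[C@H](O[Si](C)(C)C(C)(C)C)C[C@@H]12 | intermediate
31 | trimethylammonium iodide of 30 | C[N+](C)(C)CC1C(=O)O[C@H]2/C=C(\C)C/C=C/[C@@](C)(O[Si](CC)(CC)CC)CC[C@@H]3O[C@]3(C)[C@H](O[Si](C)(C)C(C)(C)C)C[C@@H]12.[I-] | intermediate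
32 | (1S,2S,3E,6E,8S,11S,12S,13R)-13-[(tert-butyldimethylsilyl)oxy]-11,12-epoxy-8-[(triethylsilyl)oxy]cembra-3,6,15(17)-trien-16,2-olide | C=C1C(=O)O[C@H]2/C=C(\C)C/C=C/[C@@](C)(O[Si](CC)(CC)CC)CC[C@@H]3O[C@]3(C)[C@H](O[Si](C)(C)C(C)(C)C)C[C@@H]12 | intermediate
33 | (1S,2S,3E,6E,8S,11S,12R,13R)-11,12-epoxy-8,13-dihydroxycembra-3,6,15(17)-trien-16,2-olide | C=C1C(=O)O[C@H]2/C=C(\C)C/C=C/[C@@](C)(O)CC[C@@H]3O[C@]3(C)[C@H](O)C[C@@H]12 | intermediate
34 | CNP0288879.2, (1S,2S,3E,6E,8S,11S,12S,13R)-13-acetoxy-11,12-epoxy-8-hydroxycembra-3,6,15(17)-trien-16,2-olide | C=C1C(=O)O[C@H]2/C=C(\C)C/C=C/[C@@](C)(O)CC[C@@H]3O[C@]3(C)[C@H](OC(C)=O)C[C@@H]12 | target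

**Step count**

Total: 23 steps. Longest linear sequence: 17 steps (steps 1–5, 7–9, 15–23).

**Steps most likely to fail, with fallbacks**

Step 20 (proposed new method). What may go wrong: oxidative cyclization onto the unactivated, remote ketone may be outrun by alkyne oligomerization or hydrosilylation, nickel may ionize the allylic C2–O bond of the lactone, or the ketone may enter the metallacycle through the wrong face. The fallback uses known chemistry and sets out from 28. Palladium-catalysed hydrostannation (Bu3SnH, PdCl2(PPh3)2 (cat.), THF, 0 °C) should give the (E)-alkenylstannane F1, to be separated from any internal regioisomer. Iododestannylation (I2, CH2Cl2, 0 °C) should give the (E)-alkenyl iodide F2 with retention. An intramolecular Nozaki–Hiyama–Kishi addition of the alkenyl iodide to the methyl ketone (CrCl2, NiCl2 (cat.), DMSO/THF, high dilution, rt) should close the 14-membered ring to the macrocyclic tertiary alcohol F3. Silylation (TESOTf, 2,6-lutidine, CH2Cl2, −78 °C) comes back to the route at 29.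

Step 15. What may go wrong: acyl transfer from the hindered, fully substituted oxirane thioester to palladium may be slow, so that protodezincation of 23 and decarbonylation take over. The fallback sets out from 20 and 15. Parikh–Doering oxidation of 20 (SO3·pyridine, DMSO, i-Pr2NEt, 0 °C) gives the epoxy aldehyde F4. Iodine–zinc exchange on 15 (Et2Zn, CuI (cat.), 50 °C, volatiles removed) gives the dialkylzinc F5. Catalytic enantioselective addition of F5 to F4 (Ti(OiPr)4, (1S,2S)-1,2-bis(trifluoromethanesulfonamido)cyclohexane (8 mol%), toluene, −20 °C) should form the C13–C14 bond and set the C13 carbinol under catalyst control. This comes back to the route at 25, so that steps 13 to 16 are not needed.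

Step 7. What may go wrong: γ-deprotonation and silylation of the enal under the soft-enolization conditions, or insufficient anti selectivity. The fallback sets out from 7. A titanium-catalysed enantioselective Mukaiyama acetate aldol (1-methoxy-1-(trimethylsilyloxy)ethene, Ti(OiPr)4/BINOL-derived Schiff base catalyst, Et2O, −10 °C; then 1 M HCl) should give the β-hydroxy ester F6. Fráter–Seebach alkylation of its dianion (LDA, 2.2 equiv, THF, −78 to −20 °C; tert-butyl bromoacetate) introduces the C15–C16 unit anti to the hydroxyl and gives the anti-succinate F7. TFA in CH2Cl2 at 0 °C cleaves the tert-butyl ester and closes the cis-lactone methyl ester F8. Me3SnOH (1,2-dichloroethane, 70 °C) gives the lactone acid F9. Mixed-anhydride reduction (isobutyl chloroformate, N-methylmorpholine; then NaBH4) comes back to the route at 14.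

**Further compounds**

F1 | step 20 | (E)-alkenylstannane: 28 with the terminal alkyne converted into (E)-CH=CH–SnBu3 | CCCC[Sn](CCCC)(CCCC)/C=C/C/C(C)=C/[C@@H]1OC(=O)C[C@@H]1C[C@@H](O[Si](C)(C)C(C)(C)C)[C@@]2(C)O[C@H]2CCC(C)=O
F2 | step 20 | (E)-alkenyl iodide: 28 with the terminal alkyne converted into (E)-CH=CHI | I/C=C/C/C(C)=C/[C@@H]1OC(=O)C[C@@H]1C[C@@H](O[Si](C)(C)C(C)(C)C)[C@@]2(C)O[C@H]2CCC(C)=O
F3 | step 20 | macrocyclic tertiary alcohol: 29 with free OH at C8 | C1C(=O)O[C@H]2/C=C(\C)C/C=C/[C@@](C)(O)CC[C@@H]3O[C@]3(C)[C@H](O[Si](C)(C)C(C)(C)C)C[C@@H]12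
F4 | step 15 | (2S,3S)-3-(but-3-en-1-yl)-2-methyloxirane-2-carbaldehyde | O=C[C@@]1(C)O[C@H]1CCC=C
F5 | step 15 | bis{[(2S,3S)-2-[(E)-2-methyl-5-(trimethylsilyl)pent-1-en-4-yn-1-yl]-5-oxooxolan-3-yl]methyl}zinc | C[Si](C)(C)C#CC/C(C)=C/[C@@H]1OC(=O)C[C@@H]1C[Zn]C[C@H]1CC(=O)O[C@H]1/C=C(C)/CC#C[Si](C)(C)C
F6 | step 7 | methyl (3R,4E)-3-hydroxy-5-methyl-8-(trimethylsilyl)oct-4-en-7-ynoate | C[Si](C)(C)C#CC/C(C)=C/[C@H](O)CC(=O)OC
F7 | step 7 | 4-tert-butyl 1-methyl (2S)-2-[(1S,2E)-1-hydroxy-3-methyl-6-(trimethylsilyl)hex-2-en-5-yn-1-yl]butanedioate | C[Si](C)(C)C#CC/C(C)=C/[C@H](O)[C@H](CC(=O)OC(C)(C)C)C(=O)OC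
F8 | step 7 | methyl (2S,3S)-2-[(E)-2-methyl-5-(trimethylsilyl)pent-1-en-4-yn-1-yl]-5-oxooxolane-3-carboxylate | C[Si](C)(C)C#CC/C(C)=C/[C@@H]1OC(=O)C[C@@H]1C(=O)OC
F9 | step 7 | (2S,3S)-2-[(E)-2-methyl-5-(trimethylsilyl)pent-1-en-4-yn-1-yl]-5-oxooxolane-3-carboxylic acid | C[Si](C)(C)C#CC/C(C)=C/[C@@H]1OC(=O)C[C@@H]1C(=O)O
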